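The plan cuts both the N1–C2 and N1–C5 bonds of the pyrrole ring at once. The ring bears carbon substituents only at C2 (acyl carbon) and C5 (CH2OH carbon), with hydrogen on C3 and C4. It therefore maps atom for atom onto a 2,5-disubstituted furan that differs only in the heteroatom. A photoredox exchange of the furan oxygen for NH builds the pyrrole in one operation and carries both side chains across. The precursor furan holds the future ketone as a racemic triethylsilyl-protected carbinol, which keeps the ring oxidisable. It holds the hydroxymethyl group as a triisopropylsilyl ether rather than an ionisable ester.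

Key step: step 5

Assumption: isomerically pure 16-methylheptadecanoic acid (not technical isostearic acid, an isomer mixture) is purchased; the carbinol carbon made in step 4 is carried as a racemate because step 7 converts it into the ketone, and the target has no stereocentre.

Step 1
Reactants: 1 furfuryl alcohol (furan-2-ylmethanol)
Product: 2 triisopropyl(furan-2-ylmethoxy)silane
Conditions: TIPSCl, imidazole, DMF, 0 °C → rt
Reagents that add atoms: chlorotriisopropylsilane, CC(C)[Si](Cl)(C(C)C)C(C)C
Why: Imidazole-promoted O-silylation of a primary alcohol runs under non-acidic conditions that suit the acid-sensitive furfuryl system, and the bulky silyl ether withstands butyllithium, ammonia and the later selective fluoride treatment.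

Step 2
Reactants: 3 16-methylheptadecanoic acid
Product: 5 N-methoxy-N,16-dimethylheptadecanamide, via acyl imidazolide 4 (not isolated)
Conditions: 1,1'-carbonyldiimidazole, CH2Cl2, rt; MeNH(OMe)·HCl, rt
Reagents that add atoms: N,O-dimethylhydroxylamine hydrochloride, CNOC.Cl; 1,1'-carbonyldiimidazole, O=C(n1ccnc1)n1ccnc1 (supplies the imidazolyl group of 4 only)
Why: Weinreb amide formation through carbonyldiimidazole activation is a mild acyl substitution on an unhindered fatty acid, and everything formed beside 5 is gaseous or water-soluble.

Step 3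
Reactants: 5 N-methoxy-N,16-dimethylheptadecanamide
Product: 7 16-methylheptadecanal, via aluminium hemiaminal 6 (not isolated)
Conditions: diisobutylaluminium hydride, THF, −78 °C; aq potassium sodium tartrate
Reagents that add atoms: diisobutylaluminium hydride, CC(C)C[AlH]CC(C)C (its aluminium fragment stays in 6 only; 7 gains hydrogen alone)
Why: In this Weinreb amide reduction one hydride is delivered to give chelated adduct 6, which is stable at low temperature and releases the aldehyde only on aqueous work-up, so over-reduction to the alcohol is avoided.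

Step 4
Reactants: 2 triisopropyl(furan-2-ylmethoxy)silane, 7 16-methylheptadecanal
Product: 10 2-[16-methyl-1-(triethylsilyloxy)heptadecyl]-5-(triisopropylsilyloxymethyl)furan (racemic), via 5-lithiofuran 8 (not isolated), via lithium alkoxide 9 (not isolated)
Conditions: 2 (1.3 equiv), n-BuLi (1.2 equiv), THF, −78 → 0 °C; 7, −78 °C; Et3SiCl, 4-dimethylaminopyridine (cat.), −78 °C → rt
Reagents that add atoms: chlorotriethylsilane, CC[Si](Cl)(CC)CC; n-butyllithium, [Li]CCCC (lithium of 8 and 9 only)
Why: Deprotonative α-lithiation of a 2-substituted furan can only take the free α-position C5, 1,2-addition of furyllithium 8 to the aldehyde forms the C5–C1′ bond and a carbinol centre that is deliberately racemic (no control needed because step 7 removes it), and alkoxide 9 is capped in the same flask by O-silylation with Et3SiCl.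

Step 5
Reactants: 10 2-[16-methyl-1-(triethylsilyloxy)heptadecyl]-5-(triisopropylsilyloxymethyl)furan (racemic), 11 ammonium carbamate
Product: 13 2-[16-methyl-1-(triethylsilyloxy)heptadecyl]-5-(triisopropylsilyloxymethyl)-1H-pyrrole (racemic), via γ-keto imine 12 (not isolated)
Conditions: 9-mesityl-3,6-di-tert-butyl-10-phenylacridinium tetrafluoroborate (5 mol %), 11 (5 equiv), ClCH2CH2Cl/MeCN, 450 nm LED, N2, rt
Reagents that add atoms: ammonium carbamate (11), NC(=O)[O-].[NH4+] (supplies N1)
Why: The photoexcited acridinium takes one electron from the electron-rich furan ring of 10, ammonia bled slowly from 11 attacks an α-carbon of the resulting radical cation, and proton loss, electron return from the reduced catalyst and scission of the ring C–O bond lead to γ-keto imine 12. The nitrogen of 12 then closes onto the remaining ketone carbon (future C2) in a 5-exo-trig, Paal–Knorr-type condensation and loss of water aromatises the ring, so N1–C2 and N1–C5 are both made, the oxygen leaves as water and no net oxidant or reductant is consumed. The closest known reaction type is the acridinium-photocatalysed furan-to-pyrrole heteroatom exchange with amines, of which the ammonium carbamate version leading to N–H pyrroles is the less explored member. No stereocentre is created, and the racemic silyloxy carbon is a spectator that step 7 flattens. Regiochemistry is not at stake because both α-carbons are substituted and attack at either one funnels into the same pyrrole, whereas chemoselectivity is secured by the carbinol oxidation level (a 2-acylfuran would resist oxidation) and by ammonia being harder to oxidise than the dialkylfuran. The two silyl ethers are poor leaving groups: unlike an ester they cannot acylate nitrogen or depart from the electron-rich N–H pyrrole to give an azafulvene, and they block enol-type tautomerisation next to the imine of 12.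

Step 6
Reactants: 13 2-[16-methyl-1-(triethylsilyloxy)heptadecyl]-5-(triisopropylsilyloxymethyl)-1H-pyrrole (racemic)
Product: 14 16-methyl-1-[5-(triisopropylsilyloxymethyl)-1H-pyrrol-2-yl]heptadecan-1-ol (racemic)
Conditions: Bu4NF/AcOH (1:1, 1.2 equiv), THF, 0 °C
Reagents that add atoms: none
Why: Fluoride-mediated desilylation is governed by steric bulk at silicon, so the triethylsilyl ether should be cleaved far faster than the triisopropylsilyl ether, while the acetic acid buffer keeps the medium close to neutral so that carbinol 14, which is taken on without storage, does not ionise.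

Step 7
Reactants: 14 16-methyl-1-[5-(triisopropylsilyloxymethyl)-1H-pyrrol-2-yl]heptadecan-1-ol (racemic)
Product: 15 16-methyl-1-[5-(triisopropylsilyloxymethyl)-1H-pyrrol-2-yl]heptadecan-1-one
Conditions: activated MnO2 (excess), CH2Cl2, rt
Reagents that add atoms: none
Why: MnO2 oxidation of an activated (pyrrylic, benzylic-type) alcohol proceeds under neutral heterogeneous conditions, removes the racemic centre, leaves the silyl ether alone and should stop by itself because the 2-acylpyrrole formed is a deactivated vinylogous amide.

Step 8
Reactants: 15 16-methyl-1-[5-(triisopropylsilyloxymethyl)-1H-pyrrol-2-yl]heptadecan-1-one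
Product: 16 1-[5-(hydroxymethyl)-1H-pyrrol-2-yl]-16-methylheptadecan-1-one (target)
Conditions: Bu4NF, THF, 0 °C → rt; H2O
Reagents that add atoms: none
Why: Fluoride cleavage of the primary silyl ether is safe at this stage because the 5-acyl group now tempers the ring, and the absence of alcohol solvent or alkoxide excludes conversion of the CH2O group into an alkyl ether by elimination–addition.

Compound list
1 | furfuryl alcohol (furan-2-ylmethanol) | OCc1ccco1 | starting material
2 | triisopropyl(furan-2-ylmethoxy)silane | CC(C)[Si](OCc1ccco1)(C(C)C)C(C)C | intermediate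
3 | 16-methylheptadecanoic acid | CC(C)CCCCCCCCCCCCCCC(=O)O | starting material
4 | 1-(imidazol-1-yl)-16-methylheptadecan-1-one (acyl imidazolide) | CC(C)CCCCCCCCCCCCCCC(=O)n1ccnc1 | intermediate
5 | N-methoxy-N,16-dimethylheptadecanamide | CC(C)CCCCCCCCCCCCCCC(=O)N(C)OC | intermediate
6 | diisobutylaluminium 1-[methoxy(methyl)amino]-16-methylheptadecan-1-olate (aluminium hemiaminal) | CC(C)CCCCCCCCCCCCCCC(O[Al](CC(C)C)CC(C)C)N(C)OC | intermediate
7 | 16-methylheptadecanal | CC(C)CCCCCCCCCCCCCCC=O | intermediate
8 | [5-(triisopropylsilyloxymethyl)furan-2-yl]lithium | [Li]c1ccc(CO[Si](C(C)C)(C(C)C)C(C)C)o1 | intermediate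
9 | lithium 16-methyl-1-[5-(triisopropylsilyloxymethyl)furan-2-yl]heptadecan-1-olate (racemic) | CC(C)CCCCCCCCCCCCCCC([O-])c1ccc(CO[Si](C(C)C)(C(C)C)C(C)C)o1.[Li+] | intermediate
10 | 2-[16-methyl-1-(triethylsilyloxy)heptadecyl]-5-(triisopropylsilyloxymethyl)furan (racemic) | CC(C)CCCCCCCCCCCCCCC(O[Si](CC)(CC)CC)c1ccc(CO[Si](C(C)C)(C(C)C)C(C)C)o1 | intermediate
11 | ammonium carbamate | NC(=O)[O-].[NH4+] | starting material
12 | 2-imino-21-methyl-6-(triethylsilyloxy)-1-(triisopropylsilyloxy)docosan-5-one (racemic) | CC(C)CCCCCCCCCCCCCCC(O[Si](CC)(CC)CC)C(=O)CCC(=N)CO[Si](C(C)C)(C(C)C)C(C)C | intermediate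
13 | 2-[16-methyl-1-(triethylsilyloxy)heptadecyl]-5-(triisopropylsilyloxymethyl)-1H-pyrrole (racemic) | CC(C)CCCCCCCCCCCCCCC(O[Si](CC)(CC)CC)c1ccc(CO[Si](C(C)C)(C(C)C)C(C)C)[nH]1 | intermediate
14 | 16-methyl-1-[5-(triisopropylsilyloxymethyl)-1H-pyrrol-2-yl]heptadecan-1-ol (racemic) | CC(C)CCCCCCCCCCCCCCC(O)c1ccc(CO[Si](C(C)C)(C(C)C)C(C)C)[nH]1 | intermediate
15 | 16-methyl-1-[5-(triisopropylsilyloxymethyl)-1H-pyrrol-2-yl]heptadecan-1-one | CC(C)CCCCCCCCCCCCCCC(=O)c1ccc(CO[Si](C(C)C)(C(C)C)C(C)C)[nH]1 | intermediate
16 | 1-[5-(hydroxymethyl)-1H-pyrrol-2-yl]-16-methylheptadecan-1-one | CC(C)CCCCCCCCCCCCCCC(=O)c1ccc(CO)[nH]1 | target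

Total step count: 8.
Longest linear sequence: 7 steps (3 → 5 → 7 → 10 → 13 → 14 → 15 → 16). The branch from 1 joins at step 4.

Steps most likely to fail

**Step 5 (key step).**
- Possible failure: back electron transfer may outrun ammonia capture. The radical cation may lose a proton at the silyloxy-bearing carbon. The catalyst may oxidise the nitrogen source. The pyrrole, which is more electron-rich than the furan it comes from, may erode by photo-oxidation as it builds up.
- Fallback: the same two N–C bonds are made thermally in three known operations.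
- Setting out from 10, oxidative furan opening with 3-chloroperbenzoic acid and NaHCO3 in CH2Cl2 at 0 °C should give (Z)-21-methyl-6-(triethylsilyloxy)-1-(triisopropylsilyloxy)docos-3-ene-2,5-dione F1.
- Hydrogenation of the electron-poor alkene (H2, Pd/C, EtOAc) should give 21-methyl-6-(triethylsilyloxy)-1-(triisopropylsilyloxy)docosane-2,5-dione F2.
- Paal–Knorr condensation with NH4OAc in ethanol comes back to the route at 13.

**Step 6.**
- Possible failure: insufficient discrimination between the two silyl ethers, or ionisation of the freed carbinol followed by self-condensation.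
- Fallback: the two oxygenated carbons are told apart by carbonyl reactivity instead of by protecting groups.
- Setting out from 13, excess Bu4NF in THF strips both silyl groups to 1-[5-(hydroxymethyl)-1H-pyrrol-2-yl]-16-methylheptadecan-1-ol F3.
- Excess MnO2 in CH2Cl2 oxidises both pyrrylic alcohols to 5-(16-methylheptadecanoyl)-1H-pyrrole-2-carbaldehyde F4.
- NaBH4 in THF/EtOH at low temperature should reduce only the unhindered aldehyde, because the hindered 2-acylpyrrole ketone is much less electrophilic.
- This comes back to the route at target 16 and replaces steps 6 to 8.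

**Step 7.**
- Possible failure: self-condensation of the electron-rich carbinol through azafulvenium formation on the oxide surface, or oxidation of the ring in place of the alcohol.
- Fallback: the ring is deactivated before the carbinol is unveiled.
- Setting out from 13, N-acylation with Boc2O and 4-dimethylaminopyridine in MeCN should give tert-butyl 2-[16-methyl-1-(triethylsilyloxy)heptadecyl]-5-(triisopropylsilyloxymethyl)-1H-pyrrole-1-carboxylate F5.
- Buffered fluoride as in step 6 should give tert-butyl 2-(1-hydroxy-16-methylheptadecyl)-5-(triisopropylsilyloxymethyl)-1H-pyrrole-1-carboxylate F6.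
- Dess–Martin oxidation (NaHCO3, CH2Cl2) should give tert-butyl 2-(16-methylheptadecanoyl)-5-(triisopropylsilyloxymethyl)-1H-pyrrole-1-carboxylate F7.
- K2CO3 in MeOH removes the now activated N-carbamate and comes back to the route at 15.

Further compounds
F1 | step 5 | (Z)-21-methyl-6-(triethylsilyloxy)-1-(triisopropylsilyloxy)docos-3-ene-2,5-dione (racemic) | CC(C)CCCCCCCCCCCCCCC(O[Si](CC)(CC)CC)C(=O)/C=C\C(=O)CO[Si](C(C)C)(C(C)C)C(C)C
F2 | step 5 | 21-methyl-6-(triethylsilyloxy)-1-(triisopropylsilyloxy)docosane-2,5-dione (racemic) | CC(C)CCCCCCCCCCCCCCC(O[Si](CC)(CC)CC)C(=O)CCC(=O)CO[Si](C(C)C)(C(C)C)C(C)C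
F3 | step 6 | 1-[5-(hydroxymethyl)-1H-pyrrol-2-yl]-16-methylheptadecan-1-ol (racemic) | CC(C)CCCCCCCCCCCCCCC(O)c1ccc(CO)[nH]1
F4 | step 6 | 5-(16-methylheptadecanoyl)-1H-pyrrole-2-carbaldehyde | CC(C)CCCCCCCCCCCCCCC(=O)c1ccc(C=O)[nH]1
F5 | step 7 | tert-butyl 2-[16-methyl-1-(triethylsilyloxy)heptadecyl]-5-(triisopropylsilyloxymethyl)-1H-pyrrole-1-carboxylate (racemic) | CC(C)CCCCCCCCCCCCCCC(O[Si](CC)(CC)CC)c1ccc(CO[Si](C(C)C)(C(C)C)C(C)C)n1C(=O)OC(C)(C)C
F6 | step 7 | tert-butyl 2-(1-hydroxy-16-methylheptadecyl)-5-(triisopropylsilyloxymethyl)-1H-pyrrole-1-carboxylate (racemic) | CC(C)CCCCCCCCCCCCCCC(O)c1ccc(CO[Si](C(C)C)(C(C)C)C(C)C)n1C(=O)OC(C)(C)C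
F7 | step 7 | tert-butyl 2-(16-methylheptadecanoyl)-5-(triisopropylsilyloxymethyl)-1H-pyrrole-1-carboxylate | CC(C)CCCCCCCCCCCCCCC(=O)c1ccc(CO[Si](C(C)C)(C(C)C)C(C)C)n1C(=O)OC(C)(C)C
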